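**Retrosynthetic overview**
- The target is opened at the ring carbon flanked by two carbonyls: its two prenyl groups go on last, onto the prenyl-free spiro acylphloroglucinol.
- The trione ring comes from a Claisen cyclisation: the 1,3-dianion of 6-methylheptane-2,4-dione is acylated by a bridged lactone-acid, whose free acid becomes the C6 carbonyl and whose lactone carbonyl becomes the C2 carbonyl while releasing the 7′-OH.
- The lactone-acid comes from hydro-lactonisation of a gem-diacid on a trans-hexahydroindene; the lactone fixes C7′ and the future spiro centre together.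
- Cyclopentane and cyclohexene are made in one intramolecular Diels–Alder reaction of a dienylidene malonate, itself from Knoevenagel condensation of dimethyl malonate with (R)-8-oxolinalool (SeO2 oxidation of (R)-linalool).
- Ring order: the two carbocycles of the hydrindane together, then the temporary γ-lactone, then the trione ring.

Assumption: the target is treated as the enol tautomer drawn in the given SMILES; commercial (R)-(−)-linalool of high ee supplies C3′. The route is a design from mechanistic reasoning and has not been run.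

**Route**

Step 1
Reactants: 1 (R)-(−)-linalool, (3R)-3,7-dimethylocta-1,6-dien-3-ol
Product: 2 (2E,6R)-6-hydroxy-2,6-dimethylocta-2,7-dienal (8-oxolinalool)
Conditions: SeO2 (1.2 equiv), 1,4-dioxane/H2O 30:1, 80 °C
Reagents that add atoms: selenium dioxide, O=[Se]=O
Why: Riley allylic oxidation (ene reaction then [2,3]-sigmatropic shift) attacks the (E)-methyl of the trisubstituted alkene and carries on to the (E)-enal, leaving the tertiary carbinol stereocentre from the chiral pool untouched.

Step 2
Reactants: 2 (2E,6R)-6-hydroxy-2,6-dimethylocta-2,7-dienal; 3 dimethyl malonate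
Product: 4 dimethyl 2-[(2E,6R)-6-hydroxy-2,6-dimethylocta-2,7-dien-1-ylidene]propanedioate
Conditions: piperidine (10 mol %), AcOH (10 mol %), 4 Å MS, PhMe, 70 °C
Reagents that add atoms: dimethyl malonate (3), COC(=O)CC(=O)OC
Why: Knoevenagel condensation (1,2-addition and dehydration, pulled by water removal) gives the 2-(alk-2-enylidene)malonate with the E alkene retained and no new stereocentre.

Step 3
Reactants: 4 dimethyl 2-[(2E,6R)-6-hydroxy-2,6-dimethylocta-2,7-dien-1-ylidene]propanedioate
Product: 5 dimethyl (3R,3aS,7aR)-3-hydroxy-3,7-dimethyl-2,3,3a,4,5,7a-hexahydro-1H-indene-5,5-dicarboxylate (trans-fused; 3-OH cis to C4; 3-CH3 cis to H-3a)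
Conditions: PhMe (0.01 M), BHT (5 mol %), sealed tube, 180 °C, 36 h
Reagents that add atoms: none
Why: Proposed new method: a thermal type 1 intramolecular Diels–Alder reaction in which the Knoevenagel diene (malonate carbon as one terminus) adds the unactivated vinyl group across a three-atom tether, forming cyclopentane and cyclohexene at once (closest known type: thermal cyclisation of 1,3,8-nonatrienes and of ester-terminated dienes to trans-hydrindenes); the trans fusion at C3a/C7a is expected from the exo-tether transition state because the endo one pushes the quaternary carbinol carbon against the diene methyl, and the face is set by the R carbinol placing its OH (hydrogen-bonded) under the inside ester and its CH3 outward.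

Step 4
Reactants: 5 dimethyl (3R,3aS,7aR)-3-hydroxy-3,7-dimethyl-2,3,3a,4,5,7a-hexahydro-1H-indene-5,5-dicarboxylate
Product: 6 (3R,3aS,7aR)-3-hydroxy-3,7-dimethyl-2,3,3a,4,5,7a-hexahydro-1H-indene-5,5-dicarboxylic acid
Conditions: LiOH·H2O (8 equiv), THF/MeOH/H2O, 60 °C; then 1 M HCl, 0 °C
Reagents that add atoms: lithium hydroxide (aqueous), [Li+].[OH-]
Why: Saponification of the non-enolisable gem-diester gives the malonic diacid without touching any stereocentre, and cold acidification avoids decarboxylation.

Step 5
Reactants: 6 (3R,3aS,7aR)-3-hydroxy-3,7-dimethyl-2,3,3a,4,5,7a-hexahydro-1H-indene-5,5-dicarboxylic acid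
Product: 7 (3R,3aS,5S,7S,7aR)-3,7-dihydroxy-3,7-dimethyloctahydro-1H-indene-5,5-dicarboxylic acid 5,7-lactone (bridged γ-lactone; free CO2H equatorial)
Conditions: Co(salen′) C36H52CoN2O2 (5 mol %; divalent cobalt; salen′ = (R,R)-N,N′-bis(3,5-di-tert-butylsalicylidene)cyclohexane-1,2-diaminate), N-fluoro-2,4,6-trimethylpyridinium tetrafluoroborate (1.5 equiv), PhSiH3 (1.5 equiv), acetone, 0 °C to rt
Reagents that add atoms: none
Why: Hydrogen-atom-transfer hydro-lactonisation with radical–polar crossover puts H on C6 and generates the tertiary C7 radical/cation, which only the axial carboxyl (1,3-cis) can capture, so the C7–O bond is axial with CH3 equatorial and the two carboxyls become distinct, which defines the future spiro centre.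

Step 6
Reactants: 7 (3R,3aS,5S,7S,7aR)-3,7-dihydroxy-3,7-dimethyloctahydro-1H-indene-5,5-dicarboxylic acid 5,7-lactone; 8 6-methylheptane-2,4-dione
Product: 12 (1S,3′R,3a′S,7′S,7a′R)-3′,4,7′-trihydroxy-3′,7′-dimethyl-3-(3-methylbutanoyl)octahydrospiro[cyclohex-3-ene-1,5′-indene]-2,6-dione, via acyl imidazolide 9 (not isolated), via diketone dianion 10 (not isolated), via triketo lactone 11 (not isolated)
Conditions: 7, 1,1′-carbonyldiimidazole (1.1 equiv), THF, rt; add at −78 °C to 10 [8 (4 equiv), LiN(iPr)2 (8 equiv), THF, −78 to 0 °C]; warm to 45 °C, 12 h; 1 M HCl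
Reagents that add atoms: 6-methylheptane-2,4-dione (8), CC(=O)CC(=O)CC(C)C
Why: The terminal carbon of the β-diketone 1,3-dianion is acylated by the acyl imidazolide (far more electrophilic than the hindered bridged lactone), and the resulting 3,5,7-triketo lactone then undergoes a Harris-type Claisen (Dieckmann) cyclisation of its central carbon onto the lactone carbonyl, driven by the stabilised acyl-trione anion; because the lactone carbonyl is the one cis to O-7′, the spiro centre emerges with the acyl side syn to the released 7′-OH, as in the target.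

Step 7
Reactants: 12 (1S,3′R,3a′S,7′S,7a′R)-3′,4,7′-trihydroxy-3′,7′-dimethyl-3-(3-methylbutanoyl)octahydrospiro[cyclohex-3-ene-1,5′-indene]-2,6-dione; 13 prenyl bromide (1-bromo-3-methylbut-2-ene)
Product: 14 (1S,3′R,3a′S,7′S,7a′R)-3′,4,7′-trihydroxy-3′,7′-dimethyl-5,5-bis(3-methylbut-2-en-1-yl)-3-(3-methylbutanoyl)octahydrospiro[cyclohex-3-ene-1,5′-indene]-2,6-dione (target, CNP0198642.2)
Conditions: NaOMe (3.5 equiv), 13 (2.4 equiv), MeOH, 0 °C to rt
Reagents that add atoms: prenyl bromide (13), CC(C)=CCBr
Why: Double C-alkylation of the only remaining ring CH2 (C5, between two carbonyls) by a soft allylic bromide in protic medium, as in lupulone-type prenylations of dearomatised acylphloroglucinols, creates no stereocentre and disturbs none.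

**Compound list**

1 | (R)-(−)-linalool, (3R)-3,7-dimethylocta-1,6-dien-3-ol | C=C[C@](C)(O)CCC=C(C)C | starting material
2 | (2E,6R)-6-hydroxy-2,6-dimethylocta-2,7-dienal | C=C[C@](C)(O)CC/C=C(\C)C=O | intermediate
3 | dimethyl malonate | COC(=O)CC(=O)OC | starting material
4 | dimethyl 2-[(2E,6R)-6-hydroxy-2,6-dimethylocta-2,7-dien-1-ylidene]propanedioate | C=C[C@](C)(O)CC/C=C(\C)C=C(C(=O)OC)C(=O)OC | intermediate
5 | dimethyl (3R,3aS,7aR)-3-hydroxy-3,7-dimethyl-2,3,3a,4,5,7a-hexahydro-1H-indene-5,5-dicarboxylate | COC(=O)C1(C(=O)OC)C[C@H]2[C@@H](CC[C@@]2(C)O)C(C)=C1 | intermediate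
6 | (3R,3aS,7aR)-3-hydroxy-3,7-dimethyl-2,3,3a,4,5,7a-hexahydro-1H-indene-5,5-dicarboxylic acid | OC(=O)C1(C(=O)O)C[C@H]2[C@@H](CC[C@@]2(C)O)C(C)=C1 | intermediate
7 | (3R,3aS,5S,7S,7aR)-3,7-dihydroxy-3,7-dimethyloctahydro-1H-indene-5,5-dicarboxylic acid 5,7-lactone | OC(=O)[C@@]1(C[C@H]2[C@@H](CC[C@@]2(C)O)[C@@](C)(O3)C1)C3=O | intermediate
8 | 6-methylheptane-2,4-dione | CC(=O)CC(=O)CC(C)C | starting material
9 | acyl imidazolide of 7 (imidazol-1-ylcarbonyl in place of CO2H) | O=C(n1ccnc1)[C@@]2(C[C@H]3[C@@H](CC[C@@]3(C)O)[C@@](C)(O4)C2)C4=O | intermediate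
10 | dilithium 6-methylhepta-1,3-diene-2,4-diolate (1,3-dianion of 8) | [Li+].[Li+].C=C([O-])C=C([O-])CC(C)C | intermediate
11 | 5-(7-methyl-3,5-dioxooctanoyl) analogue of 7 (triketo lactone) | CC(C)CC(=O)CC(=O)CC(=O)[C@@]1(C[C@H]2[C@@H](CC[C@@]2(C)O)[C@@](C)(O3)C1)C3=O | intermediate
12 | (1S,3′R,3a′S,7′S,7a′R)-3′,4,7′-trihydroxy-3′,7′-dimethyl-3-(3-methylbutanoyl)octahydrospiro[cyclohex-3-ene-1,5′-indene]-2,6-dione | CC(C)CC(=O)C1=C(O)CC(=O)[C@@]2(C[C@H]3[C@@H](CC[C@@]3(C)O)[C@@](C)(O)C2)C1=O | intermediate
13 | prenyl bromide, 1-bromo-3-methylbut-2-ene | CC(C)=CCBr | starting material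
14 | (1S,3′R,3a′S,7′S,7a′R)-3′,4,7′-trihydroxy-3′,7′-dimethyl-5,5-bis(3-methylbut-2-en-1-yl)-3-(3-methylbutanoyl)octahydrospiro[cyclohex-3-ene-1,5′-indene]-2,6-dione | CC(C)=CCC1(CC=C(C)C)C(=O)[C@@]2(C[C@H]3[C@@H](CC[C@@]3(C)O)[C@@](C)(O)C2)C(=O)C(C(=O)CC(C)C)=C1O | target

**Totals and risks**

Total step count: 7. Longest linear sequence: 7 steps (1 → 14).

Stereocentres: C3′ comes from 1; C3a′ and C7a′ are set in step 3; C7′ and the spiro carbon are set in step 5 and carried through step 6.

Most likely to fail, in order:

Step 3. The diene carries two esters on one terminus and the dienophile is unactivated, so the cycloaddition may be slow, and the trans-fusion and facial preferences rest on a transition-state model. Fallback, setting out from 1 and 3 and returning at 7: Mn(OAc)3·2H2O (trivalent manganese) with Cu(OAc)2·H2O in buffered AcOH adds the malonyl radical of 3 to the vinyl group of 1. 5-exo cyclisation and copper-mediated oxidation then give dimethyl 2-{[(1S,2R,5R)-2-hydroxy-2-methyl-5-(prop-1-en-2-yl)cyclopentyl]methyl}propanedioate F1. A second Mn(OAc)3/Cu(OAc)2 oxidation at 80 °C causes 6-endo cyclisation and oxidative lactonisation to the methyl ester of 7 F2. Lithium iodide (LiI) in refluxing pyridine cleaves the methyl ester and gives 7. This radical path skips 2, 4, 5 and 6, but its 5-exo diastereoselectivity and its choice between the two alkenes of 1 are less secure.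

Step 6. The acylation is at a neopentyl-type carbonyl, proton transfer may quench the dianion, and the ring closure has to beat intermolecular attack on the lactone. Fallback, setting out from 7 and 8 and returning at 12 through isolated 11: 8 is converted (Me3SiCl/Et3N, then LiN(iPr)2/Me3SiCl) into 6-methyl-2,4-bis(trimethylsilyloxy)hepta-1,3-diene F3. 7 is converted with cyanuric fluoride/pyridine into the acid fluoride of 7 F4. Fluoride-catalysed C-acylation of F3 by F4 (tetrabutylammonium difluorotriphenylsilicate, THF), followed by mild aqueous acid, gives neutral 11, which is isolated. A separate NaOMe/MeOH Claisen cyclisation then gives 12.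

Step 5. Alkene isomerisation by reversible hydrogen-atom transfer, or fluoride capture, could compete with lactonisation. Fallback, setting out from 6 and returning at 7: iodolactonisation (I2, NaHCO3, MeCN/H2O) closes the same axial carboxyl onto C7 with trans-diaxial iodine at C6, giving the 6-iodo derivative of 7 F5. Radical deiodination (Bu3SnH, azobisisobutyronitrile, PhH, 80 °C) then gives 7.

**Further compounds**

F1 | step 3 | dimethyl 2-{[(1S,2R,5R)-2-hydroxy-2-methyl-5-(prop-1-en-2-yl)cyclopentyl]methyl}propanedioate | COC(=O)C(C[C@H]1[C@@H](CC[C@@]1(C)O)C(C)=C)C(=O)OC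
F2 | step 3 | methyl ester of 7 (bridged lactone methyl ester) | COC(=O)[C@@]1(C[C@H]2[C@@H](CC[C@@]2(C)O)[C@@](C)(O3)C1)C3=O
F3 | step 6 | 6-methyl-2,4-bis(trimethylsilyloxy)hepta-1,3-diene | C=C(O[Si](C)(C)C)C=C(O[Si](C)(C)C)CC(C)C
F4 | step 6 | acid fluoride of 7 | O=C(F)[C@@]1(C[C@H]2[C@@H](CC[C@@]2(C)O)[C@@](C)(O3)C1)C3=O
F5 | step 5 | 6-iodo derivative of 7 (iodine trans-diaxial to the lactone oxygen) | OC(=O)[C@@]1(C[C@H]2[C@@H](CC[C@@]2(C)O)[C@@](C)(O3)[C@@H]1I)C3=O
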